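**Plan**

- Retrosynthesis: the two MOM ethers come off last. Before that, the C3–vinyl bond is cut together with the C1 ketone oxidation level, which leads back to a racemic aryl allylic carbinol and a vinyl sulfonate. The C1–aryl bond is then cut to farnesal and a lithiated, protected bromoresorcinol.
- Enabling feature: C3 is a quaternary carbon β to the ketone carbon C1, with the C2 methylene between them and the benzene ring (the only ring) on C1. C3 also bears a vinyl group. This is the pattern left when a vinylpalladium adds to the far carbon of the C2=C3 alkene of an aryl allylic carbinol and the metal then moves to the carbinol carbon.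
- Forward: farnesol is oxidised to farnesal, and the aryllithium from bis-MOM 4-bromoresorcinol is added to it (C1–aryl bond). Vinyl nonaflate is made from tetrahydrofuran. The Heck vinylation with relay to the ketone forms the C3–vinyl bond, and the MOM groups are then removed. No ring is formed at any stage.
- Stereochemistry: C3 (R), the only stereocentre, is set in the key step by a chiral pyridine-oxazoline ligand that distinguishes the faces of the 2E alkene. The 6E alkene is carried unchanged from (2E,6E)-farnesol.

Key step: step 5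

Assumption: the (R)-configured ligand is taken to give the 3R ketone from the 2E alkenol, by analogy with the accepted model for E-trisubstituted alkenols; should a first run show the opposite sense, the (S)-ligand replaces it with nothing else changed.

**Route**

Step 1
Reactants: 1 4-bromoresorcinol (4-bromobenzene-1,3-diol)
Product: 3 1-bromo-2,4-bis(methoxymethoxy)benzene, via disodium 4-bromobenzene-1,3-diolate 2 (not isolated)
Conditions: NaH (2.4 equiv), DMF, 0 °C; then MOMCl (2.4 equiv), 0 °C to rt
Reagents that add atoms: chloromethyl methyl ether (MOMCl), COCCl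
Why: Williamson ether synthesis, in which both phenoxide oxygens of 2 are alkylated by the very reactive α-chloro ether and nothing else in the molecule competes.

Step 2
Reactants: 4 (2E,6E)-farnesol
Product: 5 (2E,6E)-farnesal [(2E,6E)-3,7,11-trimethyldodeca-2,6,10-trienal]
Conditions: TEMPO (10 mol %), PhI(OAc)2 (1.1 equiv), MeCN/pH 7 phosphate buffer, 0 °C
Reagents that add atoms: none
Why: The oxoammonium-mediated TEMPO/PhI(OAc)2 oxidation takes a primary allylic alcohol to the enal without over-oxidation and, being buffered, should leave the 2E and 6E geometries untouched.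

Step 3
Reactants: 3 1-bromo-2,4-bis(methoxymethoxy)benzene; 5 (2E,6E)-farnesal
Product: 8 racemic (2E,6E)-1-[2,4-bis(methoxymethoxy)phenyl]-3,7,11-trimethyldodeca-2,6,10-trien-1-ol, via [2,4-bis(methoxymethoxy)phenyl]lithium 6 (not isolated), via lithium alkoxide of the carbinol 7 (not isolated)
Conditions: 3, n-BuLi (1.05 equiv), THF, −78 °C; then 5, −78 °C; then H2O; chromatography on Et3N-deactivated SiO2
Reagents that add atoms: none
Why: Bromine–lithium exchange at −78 °C is faster than ring deprotonation and gives the ortho-MOM-chelated aryllithium 6, which adds 1,2 to the enal (organolithium carbonyl addition); the carbinol centre is left racemic on purpose because step 5 oxidises it away, and the acid-labile product is kept from acid throughout.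

Step 4
Reactants: 9 tetrahydrofuran; 10 nonafluorobutane-1-sulfonyl fluoride
Product: 13 ethenyl nonafluorobutane-1-sulfonate (vinyl nonaflate), via 2-lithiotetrahydrofuran 11 (not isolated), via lithium ethenolate 12 (not isolated)
Conditions: n-BuLi (hexanes), THF, rt, 16 h; then 10, −78 °C to rt; distillation
Reagents that add atoms: none
Why: n-BuLi deprotonates tetrahydrofuran at C2 and the anion 11 fragments by [3+2] cycloreversion into ethene and the acetaldehyde enolate 12, which the hard sulfonyl fluoride sulfonylates at oxygen (enolate O-sulfonylation), a known preparation of the parent vinyl nonaflate.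

Step 5
Reactants: 8 racemic (2E,6E)-1-[2,4-bis(methoxymethoxy)phenyl]-3,7,11-trimethyldodeca-2,6,10-trien-1-ol; 13 ethenyl nonafluorobutane-1-sulfonate
Product: 14 (3R,6E)-1-[2,4-bis(methoxymethoxy)phenyl]-3-ethenyl-3,7,11-trimethyldodeca-6,10-dien-1-one
Conditions: Pd2(dba)3 (5 mol %), (R)-4-tert-butyl-2-[5-(trifluoromethyl)pyridin-2-yl]-4,5-dihydrooxazole (15 mol %), 13 (2 equiv), 2,6-di-tert-butyl-4-methylpyridine (1.5 equiv), 3 Å MS, DMA, rt
Reagents that add atoms: none
Why: Zerovalent palladium adds oxidatively to the C–O bond of 13 and the resulting cationic vinylpalladium, held by the pyridine-oxazoline ligand, inserts the C2=C3 alkene of 8 with vinyl going to the alcohol-distal C3 and palladium to C2; since C3 is then quaternary, β-hydride elimination can only use the carbinol C1–H, and palladium leaves C1 as zerovalent palladium with loss of the hydroxyl proton, so the aryl ketone forms and the racemic carbinol centre disappears. The closest known reaction type is the enantioselective redox-relay Heck alkenylation of trisubstituted alkenols with alkenyl sulfonates to give allylic quaternary carbons, applied here with the parent vinyl group; no ring is closed. The C3 stereocentre is controlled by the ligand alone: the alkene binds beside the oxazoline, its C2–H turns toward the tert-butyl group, and vinyl is delivered to the face of the 2E alkene that this leaves open, expected to be the one giving 3R with the (R)-ligand. The step needs insertion at C2=C3 and not at the C6=C7 and C10=C11 alkenes, which the C1–O bond should secure because only this alkene is polarised for attack at its distal carbon and unactivated trisubstituted alkenes insert far more slowly. The hindered pyridine and the sieves take up the sulfonic acid and water so that the acid-labile carbinol and the MOM ethers survive until the ketone has formed.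

Step 6
Reactants: 14 (3R,6E)-1-[2,4-bis(methoxymethoxy)phenyl]-3-ethenyl-3,7,11-trimethyldodeca-6,10-dien-1-one
Product: 15 (3R,6E)-1-(2,4-dihydroxyphenyl)-3-ethenyl-3,7,11-trimethyldodeca-6,10-dien-1-one (CNP0157533.1)
Conditions: HCl (0.5 M in MeOH), 40 °C
Reagents that add atoms: none
Why: Acid-catalysed methanolysis of the two aryl MOM acetals (transacetalisation to dimethoxymethane) frees both phenols under dilute acid that should spare the trisubstituted alkenes and the vinyl group, and the quaternary C3 has no way to epimerise.

**Compound list**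

1 | 4-bromoresorcinol | Oc1ccc(Br)c(O)c1 | starting material
2 | disodium 4-bromobenzene-1,3-diolate | [Na+].[Na+].[O-]c1ccc(Br)c([O-])c1 | intermediate (not isolated)
3 | 1-bromo-2,4-bis(methoxymethoxy)benzene | COCOc1ccc(Br)c(OCOC)c1 | intermediate
4 | (2E,6E)-farnesol | CC(C)=CCC/C(C)=C/CC/C(C)=C/CO | starting material
5 | (2E,6E)-farnesal | CC(C)=CCC/C(C)=C/CC/C(C)=C/C=O | intermediate
6 | [2,4-bis(methoxymethoxy)phenyl]lithium | [Li]c1ccc(OCOC)cc1OCOC | intermediate (not isolated)
7 | lithium (2E,6E)-1-[2,4-bis(methoxymethoxy)phenyl]-3,7,11-trimethyldodeca-2,6,10-trien-1-olate (racemic) | [Li]OC(/C=C(\C)CC/C=C(\C)CCC=C(C)C)c1ccc(OCOC)cc1OCOC | intermediate (not isolated)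
8 | (2E,6E)-1-[2,4-bis(methoxymethoxy)phenyl]-3,7,11-trimethyldodeca-2,6,10-trien-1-ol (racemic at C1) | OC(/C=C(\C)CC/C=C(\C)CCC=C(C)C)c1ccc(OCOC)cc1OCOC | intermediate
9 | tetrahydrofuran | C1CCOC1 | starting material
10 | nonafluorobutane-1-sulfonyl fluoride | O=S(=O)(F)C(F)(F)C(F)(F)C(F)(F)C(F)(F)F | starting material
11 | 2-lithiotetrahydrofuran | [Li]C1CCCO1 | intermediate (not isolated)
12 | lithium ethenolate | [Li]OC=C | intermediate (not isolated)
13 | ethenyl nonafluorobutane-1-sulfonate (vinyl nonaflate) | C=COS(=O)(=O)C(F)(F)C(F)(F)C(F)(F)C(F)(F)F | intermediate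
14 | (3R,6E)-1-[2,4-bis(methoxymethoxy)phenyl]-3-ethenyl-3,7,11-trimethyldodeca-6,10-dien-1-one | C=C[C@](C)(CC/C=C(\C)CCC=C(C)C)CC(=O)c1ccc(OCOC)cc1OCOC | intermediate
15 | (3R,6E)-1-(2,4-dihydroxyphenyl)-3-ethenyl-3,7,11-trimethyldodeca-6,10-dien-1-one | C=C[C@](C)(CC/C=C(\C)CCC=C(C)C)CC(=O)c1ccc(O)cc1O | target

**Step count and risks**

Total step count: 6. Longest linear sequence: 4 steps (step 1 or step 2, then steps 3, 5 and 6).

Steps most likely to fail:

Step 5. The electron-rich aryl ring makes the C1 oxygen easy to lose, by ionisation or by β-hydroxide elimination from the C2-palladium intermediate. The bulky secondary carbinol also slows insertion at C2=C3, which gives the remote alkenes time to react. The fallback sets out from 4 and comes back at 14. The same vinylation is run on farnesol 4 itself with 13 and the step 5 catalyst; a primary trisubstituted allylic alcohol cannot ionise, is less hindered and belongs to the substrate class on which this relay alkenylation is best established. It should give the aldehyde (3R,6E)-3-ethenyl-3,7,11-trimethyldodeca-6,10-dienal F1. Aryllithium 6, made from 3 as in step 3, is added at −78 °C to give the lithium alkoxide of the adduct F2, which water converts to the secondary alcohol (3R,6E)-1-[2,4-bis(methoxymethoxy)phenyl]-3-ethenyl-3,7,11-trimethyldodeca-6,10-dien-1-ol F3 as a mixture of C1 epimers. Dess–Martin oxidation of the alcohol then gives 14.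

Step 3. The basic aryllithium may deprotonate farnesal at its γ-positions instead of adding, with loss of material and scrambling of the 2E geometry. The fallback sets out from 5 and comes back at 8; it reaches the carbinol by acylation and reduction. Pinnick oxidation (NaClO2, NaH2PO4, 2-methyl-2-butene) gives (2E,6E)-farnesoic acid F4. Amide coupling with N,O-dimethylhydroxylamine gives the Weinreb amide (2E,6E)-N-methoxy-N,3,7,11-tetramethyldodeca-2,6,10-trienamide F5. Aryllithium 6 adds once to give the chelated lithium N-methoxy-N-methyl hemiaminal adduct F6, which on aqueous work-up collapses to the enone (2E,6E)-1-[2,4-bis(methoxymethoxy)phenyl]-3,7,11-trimethyldodeca-2,6,10-trien-1-one F7. Luche reduction (NaBH4, CeCl3·7H2O, MeOH, 0 °C) reduces the enone 1,2 to 8.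

Step 6. Protonation of the trisubstituted alkenes (cation–olefin cyclisation or addition of methanol) may compete with the slower cleavage of the para MOM ether. The fallback sets out from 1 and comes back at 15; it replaces the acetals by silyl ethers so that fluoride, not acid, ends the synthesis. Compound 1 with i-Pr3SiCl and imidazole gives 1-bromo-2,4-bis(triisopropylsilyloxy)benzene F8, whose bulky silyl groups should resist migration to carbon. Bromine–lithium exchange gives [2,4-bis(triisopropylsilyloxy)phenyl]lithium F9, and addition to 5 gives the lithium alkoxide of the silyl-protected carbinol F10. Water then gives racemic (2E,6E)-1-[2,4-bis(triisopropylsilyloxy)phenyl]-3,7,11-trimethyldodeca-2,6,10-trien-1-ol F11. The step 5 vinylation with 13 gives (3R,6E)-1-[2,4-bis(triisopropylsilyloxy)phenyl]-3-ethenyl-3,7,11-trimethyldodeca-6,10-dien-1-one F12, and Bu4NF buffered with AcOH in THF at 0 °C releases 15.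

**Further compounds**

F1 | step 5 | (3R,6E)-3-ethenyl-3,7,11-trimethyldodeca-6,10-dienal | C=C[C@](C)(CC/C=C(\C)CCC=C(C)C)CC=O
F2 | step 5 | lithium (3R,6E)-1-[2,4-bis(methoxymethoxy)phenyl]-3-ethenyl-3,7,11-trimethyldodeca-6,10-dien-1-olate (C1 epimers) | C=C[C@](C)(CC/C=C(\C)CCC=C(C)C)CC(O[Li])c1ccc(OCOC)cc1OCOC
F3 | step 5 | (3R,6E)-1-[2,4-bis(methoxymethoxy)phenyl]-3-ethenyl-3,7,11-trimethyldodeca-6,10-dien-1-ol (C1 epimers) | C=C[C@](C)(CC/C=C(\C)CCC=C(C)C)CC(O)c1ccc(OCOC)cc1OCOC
F4 | step 3 | (2E,6E)-farnesoic acid | CC(C)=CCC/C(C)=C/CC/C(C)=C/C(=O)O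
F5 | step 3 | (2E,6E)-N-methoxy-N,3,7,11-tetramethyldodeca-2,6,10-trienamide | CC(C)=CCC/C(C)=C/CC/C(C)=C/C(=O)N(C)OC
F6 | step 3 | lithium (2E,6E)-1-[2,4-bis(methoxymethoxy)phenyl]-1-[methoxy(methyl)amino]-3,7,11-trimethyldodeca-2,6,10-trien-1-olate | [Li]OC(/C=C(\C)CC/C=C(\C)CCC=C(C)C)(N(C)OC)c1ccc(OCOC)cc1OCOC
F7 | step 3 | (2E,6E)-1-[2,4-bis(methoxymethoxy)phenyl]-3,7,11-trimethyldodeca-2,6,10-trien-1-one | O=C(/C=C(\C)CC/C=C(\C)CCC=C(C)C)c1ccc(OCOC)cc1OCOC
F8 | step 6 | 1-bromo-2,4-bis(triisopropylsilyloxy)benzene | CC(C)[Si](Oc1ccc(Br)c(O[Si](C(C)C)(C(C)C)C(C)C)c1)(C(C)C)C(C)C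
F9 | step 6 | [2,4-bis(triisopropylsilyloxy)phenyl]lithium | [Li]c1ccc(O[Si](C(C)C)(C(C)C)C(C)C)cc1O[Si](C(C)C)(C(C)C)C(C)C
F10 | step 6 | lithium (2E,6E)-1-[2,4-bis(triisopropylsilyloxy)phenyl]-3,7,11-trimethyldodeca-2,6,10-trien-1-olate (racemic) | [Li]OC(/C=C(\C)CC/C=C(\C)CCC=C(C)C)c1ccc(O[Si](C(C)C)(C(C)C)C(C)C)cc1O[Si](C(C)C)(C(C)C)C(C)C
F11 | step 6 | (2E,6E)-1-[2,4-bis(triisopropylsilyloxy)phenyl]-3,7,11-trimethyldodeca-2,6,10-trien-1-ol (racemic at C1) | OC(/C=C(\C)CC/C=C(\C)CCC=C(C)C)c1ccc(O[Si](C(C)C)(C(C)C)C(C)C)cc1O[Si](C(C)C)(C(C)C)C(C)C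
F12 | step 6 | (3R,6E)-1-[2,4-bis(triisopropylsilyloxy)phenyl]-3-ethenyl-3,7,11-trimethyldodeca-6,10-dien-1-one | C=C[C@](C)(CC/C=C(\C)CCC=C(C)C)CC(=O)c1ccc(O[Si](C(C)C)(C(C)C)C(C)C)cc1O[Si](C(C)C)(C(C)C)C(C)C
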